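**Retrosynthetic overview**

1. The strategy rests on the carbocycle of unit A (C4a–C5–C6–C7–C8–C8a): its 6,7-diol is cis and lies anti to the C5 aryloxy and C8 hydroxy groups, which are cis to each other. This is the pattern left by osmylation of a C6=C7 alkene from the face opposite both allylic oxygens.
2. C6–O and C7–O are cut first (dihydroxylation), then C6=C7 (ring-closing metathesis of a 4-pyranone with a 1-(aryloxy)allyl arm on C4a and a 1-(silyloxy)allyl arm on C8a); both are run in one flask.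
3. The C5–O aryl ether comes from iridium-catalysed branched allylic etherification of an (E)-allyl carbonate on C4a with the 6-hydroxychromone (unit B). The allyl arm comes from Suzuki coupling of a C4a-iodopyranone.
4. The iodopyranone comes from an ynone built from an (S)-enynol silyl ether (future C8) and a masked β-keto amide, by amine addition, iodination and acid ring closure.
5. Ring order: the chromone of unit B and the pyranone of unit A are made separately first; the carbocycle of unit A is closed last.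

Key step: step 15

Remark 1: the lipase is assumed to follow the Kazlauskas preference with the silylethynyl group as the large substituent, so the (R)-alcohol is acetylated and the (S)-alcohol is recovered; were the sense reversed, the acetate would be methanolysed and carried on.
Remark 2: L is (Ra)-1,1'-binaphthalene-2,2'-diyl N,N-bis[(1R)-1-phenylethyl]phosphoramidite, assumed to give the (R)-configured branched aryl ether from an (E)-3-arylallyl carbonate; its mirror image would be used if the sense proved opposite.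
Remark 3: (E)-3-(pinacolboryl)prop-2-en-1-ol is taken as a purchasable reagent (otherwise one hydroboration step from propargyl alcohol and pinacolborane).

**Route**

Step 1
Reactants: 1 trimethylsilylacetylene; 2 acrolein
Product: 3 rac-5-(trimethylsilyl)pent-1-en-4-yn-3-ol
Conditions: nBuLi, THF, −78 °C; then 2; aq. NH4Cl
Reagents that add atoms: none
Why: 1,2-addition of the lithium acetylide to the aldehyde (acetylide addition) is faster than conjugate addition at low temperature and should give the racemic enynol.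

Step 2
Reactants: 3 rac-5-(trimethylsilyl)pent-1-en-4-yn-3-ol
Product: 4 (3S)-5-(trimethylsilyl)pent-1-en-4-yn-3-ol
Conditions: vinyl acetate, Amano lipase AK, hexane, rt, stopped just past half conversion
Reagents that add atoms: none
Why: lipase-catalysed kinetic resolution by transesterification should acetylate the (R)-alcohol and leave the (S)-alcohol, whose carbinol carbon becomes C8.

Step 3
Reactants: 4 (3S)-5-(trimethylsilyl)pent-1-en-4-yn-3-ol
Product: 5 tert-butyldimethyl{[(3S)-5-(trimethylsilyl)pent-1-en-4-yn-3-yl]oxy}silane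
Conditions: TBSCl, imidazole, DMF, rt
Reagents that add atoms: tert-butyldimethylsilyl chloride, CC(C)(C)[Si](C)(C)Cl
Why: O-silylation of a secondary alcohol via the silylimidazolium (Corey conditions) does not touch the stereocentre.

Step 4
Reactants: 5 tert-butyldimethyl{[(3S)-5-(trimethylsilyl)pent-1-en-4-yn-3-yl]oxy}silane
Product: 6 tert-butyldimethyl{[(3S)-pent-1-en-4-yn-3-yl]oxy}silane
Conditions: K2CO3 (cat.), MeOH, rt
Reagents that add atoms: none
Why: methanolysis cleaves the alkynyl C–Si bond selectively, while the hindered silyl ether and the carbinol centre are stable to carbonate.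

Step 5
Reactants: 7 ethyl 3-oxo-5-phenylpentanoate
Product: 8 ethyl (2E)-3-methoxy-5-phenylpent-2-enoate
Conditions: HC(OMe)3, H2SO4 (cat.), rt
Reagents that add atoms: trimethyl orthoformate, COC(OC)OC
Why: acid-catalysed ketalisation of the keto group and loss of methanol should give the (E)-enol ether, which masks the ketone in a non-enolisable, acid-labile form.

Step 6
Reactants: 8 ethyl (2E)-3-methoxy-5-phenylpent-2-enoate
Product: 9 (2E)-N,3-dimethoxy-N-methyl-5-phenylpent-2-enamide
Conditions: MeNH(OMe)·HCl, iPrMgCl, THF, −20 to 0 °C; aq. NH4Cl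
Reagents that add atoms: N,O-dimethylhydroxylamine hydrochloride, CNOC.Cl
Why: aminolysis of the ester by the chloromagnesium amide (Weinreb amide formation) should proceed without touching the enol ether.

Step 7
Reactants: 6 tert-butyldimethyl{[(3S)-pent-1-en-4-yn-3-yl]oxy}silane; 9 (2E)-N,3-dimethoxy-N-methyl-5-phenylpent-2-enamide
Product: 10 (3S,7E)-3-(tert-butyldimethylsilyloxy)-8-methoxy-10-phenyldeca-1,7-dien-4-yn-6-one
Conditions: nBuLi, THF, −78 °C; then 9, −78 to 0 °C; aq. NH4Cl
Reagents that add atoms: none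
Why: Weinreb ketone synthesis, in which the chelated tetrahedral adduct of the lithium acetylide stops at the ynone stage, and the terminal alkyne is deprotonated far faster than the carbinol C–H.

Step 8
Reactants: 10 (3S,7E)-3-(tert-butyldimethylsilyloxy)-8-methoxy-10-phenyldeca-1,7-dien-4-yn-6-one
Product: 13 3-iodo-6-(2-phenylethyl)-2-[(1S)-1-(tert-butyldimethylsilyloxy)prop-2-en-1-yl]-4H-pyran-4-one, via enaminone 11 (not isolated), via iodo-enaminone 12 (not isolated)
Conditions: pyrrolidine (1.0 equiv), CH2Cl2, 0 °C; NIS, −20 °C; then THF–AcOH–H2O, 40 °C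
Reagents that add atoms: N-iodosuccinimide, O=C1CCC(=O)N1I; water, O
Why: aza-Michael addition of the amine to the ynone, electrophilic iodination at the enaminone carbon (far more nucleophilic than the methoxy-enone carbon) and acid hydrolysis with addition–elimination ring closure should give the γ-pyranone with iodine fixed next to the silyloxyallyl arm.

Step 9
Reactants: 13 3-iodo-6-(2-phenylethyl)-2-[(1S)-1-(tert-butyldimethylsilyloxy)prop-2-en-1-yl]-4H-pyran-4-one; 14 (2E)-3-(4,4,5,5-tetramethyl-1,3,2-dioxaborolan-2-yl)prop-2-en-1-ol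
Product: 15 3-[(1E)-3-hydroxyprop-1-en-1-yl]-6-(2-phenylethyl)-2-[(1S)-1-(tert-butyldimethylsilyloxy)prop-2-en-1-yl]-4H-pyran-4-one
Conditions: Pd(dppf)Cl2 (5 mol%), K3PO4, THF–H2O, 40 °C
Reagents that add atoms: none
Why: Suzuki–Miyaura coupling (oxidative addition of zerovalent palladium into the C–I bond of the iodo enone, transmetalation, reductive elimination) keeps the (E)-geometry of the boronate, and the mild base spares the C–H at the silyloxy carbon.

Step 10
Reactants: 15 3-[(1E)-3-hydroxyprop-1-en-1-yl]-6-(2-phenylethyl)-2-[(1S)-1-(tert-butyldimethylsilyloxy)prop-2-en-1-yl]-4H-pyran-4-one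
Product: 16 methyl (2E)-3-{4-oxo-6-(2-phenylethyl)-2-[(1S)-1-(tert-butyldimethylsilyloxy)prop-2-en-1-yl]-4H-pyran-3-yl}prop-2-en-1-yl carbonate
Conditions: ClCO2Me, pyridine, CH2Cl2, 0 °C
Reagents that add atoms: methyl chloroformate, COC(=O)Cl
Why: acylation of the primary allylic alcohol gives the carbonate leaving group needed for the allylic substitution.

Step 11
Reactants: 17 2',4',5'-trihydroxyacetophenone
Product: 18 1-[4-(benzyloxy)-2,5-dihydroxyphenyl]ethan-1-one
Conditions: BnBr (1.0 equiv), NaHCO3, DMF, 40 °C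
Reagents that add atoms: benzyl bromide, BrCc1ccccc1
Why: Williamson etherification with a weak base should take the most acidic hydroxyl, the one para to the acetyl group, while the 2'-hydroxyl is held by its hydrogen bond to the carbonyl and the 5'-hydroxyl is less acidic.

Step 12
Reactants: 18 1-[4-(benzyloxy)-2,5-dihydroxyphenyl]ethan-1-one
Product: 19 1-[4-(benzyloxy)-2-hydroxy-5-(methoxymethoxy)phenyl]ethan-1-one
Conditions: MOMCl, iPr2NEt, CH2Cl2, 0 °C
Reagents that add atoms: chloromethyl methyl ether, COCCl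
Why: acetal protection goes to the free 5'-phenol and not to the chelated 2'-phenol.

Step 13
Reactants: 19 1-[4-(benzyloxy)-2-hydroxy-5-(methoxymethoxy)phenyl]ethan-1-one; 20 methyl 3-phenylpropanoate
Product: 22 7-(benzyloxy)-6-hydroxy-2-(2-phenylethyl)-4H-chromen-4-one, via diketone 21 (not isolated)
Conditions: NaH, THF, reflux; then conc. HCl, MeOH, 65 °C
Reagents that add atoms: none
Why: Claisen condensation of the acetophenone enolate with the ester gives the β-diketone, and acid then closes the chromone by cyclodehydration and removes the methoxymethyl group while the benzyl ether stays.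

Step 14
Reactants: 16 methyl (2E)-3-{4-oxo-6-(2-phenylethyl)-2-[(1S)-1-(tert-butyldimethylsilyloxy)prop-2-en-1-yl]-4H-pyran-3-yl}prop-2-en-1-yl carbonate; 22 7-(benzyloxy)-6-hydroxy-2-(2-phenylethyl)-4H-chromen-4-one
Product: 23 3-[(1R)-1-{[7-(benzyloxy)-4-oxo-2-(2-phenylethyl)-4H-chromen-6-yl]oxy}prop-2-en-1-yl]-2-[(1S)-1-(tert-butyldimethylsilyloxy)prop-2-en-1-yl]-6-(2-phenylethyl)-4H-pyran-4-one
Conditions: 22, LiN(SiMe3)2, THF, 0 °C; then 16, [Ir(cod)Cl]2 (2 mol%), L (4 mol%), THF, 50 °C; aq. NH4Cl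
Reagents that add atoms: none
Why: iridium-catalysed asymmetric allylic etherification, in which the carbonate ionises to an allyl complex of trivalent iridium and the lithium aryloxide attacks the substituted terminus, should give the branched ether with the C5 configuration set by the ligand (catalyst control).

Step 15
Reactants: 23 3-[(1R)-1-{[7-(benzyloxy)-4-oxo-2-(2-phenylethyl)-4H-chromen-6-yl]oxy}prop-2-en-1-yl]-2-[(1S)-1-(tert-butyldimethylsilyloxy)prop-2-en-1-yl]-6-(2-phenylethyl)-4H-pyran-4-one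
Product: 25 (5S,6S,7R,8S)-5-{[7-(benzyloxy)-4-oxo-2-(2-phenylethyl)-4H-chromen-6-yl]oxy}-8-(tert-butyldimethylsilyloxy)-6,7-dihydroxy-2-(2-phenylethyl)-5,6,7,8-tetrahydro-4H-chromen-4-one, via diene 24 (not isolated)
Conditions: second-generation Grubbs catalyst RuCl2(=CHPh)(H2IMes)(PCy3) (5 mol%), CH2Cl2, 40 °C; then acetone–H2O, NMO, OsO4 (5 mol%), 0 °C to rt
Reagents that add atoms: osmium tetroxide (catalytic oxygen carrier), O=[Os](=O)(=O)=O; N-methylmorpholine N-oxide, C[N+]1([O-])CCOCC1; water, O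
Why: The ruthenium alkylidene engages one vinyl group and then the other through [2+2] cycloaddition and cycloreversion (Chauvin mechanism), so the six-membered carbocycle C4a–C5–C6=C7–C8–C8a closes by ring-closing metathesis of two monosubstituted alkenes held ortho on the planar pyranone, with loss of ethene. The closest known reaction types are ring-closing metathesis of ortho-bis(1-oxyallyl)arenes to 1,4-dioxygenated 1,4-dihydronaphthalenes and the Upjohn dihydroxylation of conduritol-type cyclohexenes. Diene 24 could aromatise by 1,4-elimination of the phenol, so it is osmylated in the same flask without isolation. OsO4 adds suprafacially in a (3+2) manner to C6=C7, and hydrolysis of the osmate ester gives the cis-diol while NMO returns the osmium to OsO4. C6 and C7 are set together by substrate control: the C5 aryloxy and the C8 silyloxy groups sit on the same ring face, so osmium adds from the opposite face, anti to both allylic oxygens. The step needs chemoselectivity, secured because the pyranone and chromone double bonds are vinylogous ester bonds that are unreactive toward OsO4, and facial selectivity, secured by the two cis-disposed allylic substituents, one of them the bulky silyl ether.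

Step 16
Reactants: 25 (5S,6S,7R,8S)-5-{[7-(benzyloxy)-4-oxo-2-(2-phenylethyl)-4H-chromen-6-yl]oxy}-8-(tert-butyldimethylsilyloxy)-6,7-dihydroxy-2-(2-phenylethyl)-5,6,7,8-tetrahydro-4H-chromen-4-one
Product: 26 (5S,6S,7R,8S)-5-{[7-(benzyloxy)-4-oxo-2-(2-phenylethyl)-4H-chromen-6-yl]oxy}-6,7,8-trihydroxy-2-(2-phenylethyl)-5,6,7,8-tetrahydro-4H-chromen-4-one
Conditions: HF·pyridine, pyridine, THF, 0 °C to rt
Reagents that add atoms: none
Why: fluoride-driven cleavage of the silyl ether under buffered, non-basic conditions avoids deprotonation at C8 and leaves the aryl ether and the benzyl ether untouched.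

Step 17
Reactants: 26 (5S,6S,7R,8S)-5-{[7-(benzyloxy)-4-oxo-2-(2-phenylethyl)-4H-chromen-6-yl]oxy}-6,7,8-trihydroxy-2-(2-phenylethyl)-5,6,7,8-tetrahydro-4H-chromen-4-one
Product: 27 (5S,6S,7R,8S)-6,7,8-trihydroxy-5-{[7-hydroxy-4-oxo-2-(2-phenylethyl)-4H-chromen-6-yl]oxy}-2-(2-phenylethyl)-5,6,7,8-tetrahydro-4H-chromen-4-one (CNP0248258.1)
Conditions: BCl3, pentamethylbenzene, CH2Cl2, −78 °C; then MeOH
Reagents that add atoms: none
Why: Lewis-acid cleavage of the aryl benzyl ether at low temperature, with pentamethylbenzene trapping the benzyl cation (Friedel–Crafts capture), should free the phenol without hydrogenation conditions that could reduce the pyranone or cut the C5–O bond.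

**Compound list**

1 | trimethylsilylacetylene | C#C[Si](C)(C)C | starting material
2 | acrolein | C=CC=O | starting material
3 | rac-5-(trimethylsilyl)pent-1-en-4-yn-3-ol | C=CC(O)C#C[Si](C)(C)C | intermediate
4 | (3S)-5-(trimethylsilyl)pent-1-en-4-yn-3-ol | C=C[C@H](O)C#C[Si](C)(C)C | intermediate
5 | tert-butyldimethyl{[(3S)-5-(trimethylsilyl)pent-1-en-4-yn-3-yl]oxy}silane | C=C[C@H](O[Si](C)(C)C(C)(C)C)C#C[Si](C)(C)C | intermediate
6 | tert-butyldimethyl{[(3S)-pent-1-en-4-yn-3-yl]oxy}silane | C=C[C@H](O[Si](C)(C)C(C)(C)C)C#C | intermediate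
7 | ethyl 3-oxo-5-phenylpentanoate | CCOC(=O)CC(=O)CCc1ccccc1 | starting material
8 | ethyl (2E)-3-methoxy-5-phenylpent-2-enoate | CCOC(=O)/C=C(/OC)CCc1ccccc1 | intermediate
9 | (2E)-N,3-dimethoxy-N-methyl-5-phenylpent-2-enamide | CON(C)C(=O)/C=C(/OC)CCc1ccccc1 | intermediate
10 | (3S,7E)-3-(tert-butyldimethylsilyloxy)-8-methoxy-10-phenyldeca-1,7-dien-4-yn-6-one | C=C[C@H](O[Si](C)(C)C(C)(C)C)C#CC(=O)/C=C(/OC)CCc1ccccc1 | intermediate
11 | (3S,4E,7E)-3-(tert-butyldimethylsilyloxy)-8-methoxy-10-phenyl-4-(pyrrolidin-1-yl)deca-1,4,7-trien-6-one (not isolated; aminovinyl geometry of no consequence) | C=C[C@H](O[Si](C)(C)C(C)(C)C)/C(N1CCCC1)=C\C(=O)/C=C(/OC)CCc1ccccc1 | intermediate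
12 | (3S,4Z,7E)-3-(tert-butyldimethylsilyloxy)-5-iodo-8-methoxy-10-phenyl-4-(pyrrolidin-1-yl)deca-1,4,7-trien-6-one (not isolated; aminovinyl geometry of no consequence) | C=C[C@H](O[Si](C)(C)C(C)(C)C)/C(N1CCCC1)=C(/I)C(=O)/C=C(/OC)CCc1ccccc1 | intermediate
13 | 3-iodo-6-(2-phenylethyl)-2-[(1S)-1-(tert-butyldimethylsilyloxy)prop-2-en-1-yl]-4H-pyran-4-one | O=c1cc(CCc2ccccc2)oc([C@@H](O[Si](C)(C)C(C)(C)C)C=C)c1I | intermediate
14 | (2E)-3-(4,4,5,5-tetramethyl-1,3,2-dioxaborolan-2-yl)prop-2-en-1-ol | OC/C=C/B1OC(C)(C)C(C)(C)O1 | starting material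
15 | 3-[(1E)-3-hydroxyprop-1-en-1-yl]-6-(2-phenylethyl)-2-[(1S)-1-(tert-butyldimethylsilyloxy)prop-2-en-1-yl]-4H-pyran-4-one | O=c1cc(CCc2ccccc2)oc([C@@H](O[Si](C)(C)C(C)(C)C)C=C)c1/C=C/CO | intermediate
16 | methyl (2E)-3-{4-oxo-6-(2-phenylethyl)-2-[(1S)-1-(tert-butyldimethylsilyloxy)prop-2-en-1-yl]-4H-pyran-3-yl}prop-2-en-1-yl carbonate | O=c1cc(CCc2ccccc2)oc([C@@H](O[Si](C)(C)C(C)(C)C)C=C)c1/C=C/COC(=O)OC | intermediate
17 | 2',4',5'-trihydroxyacetophenone | CC(=O)c1cc(O)c(O)cc1O | starting material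
18 | 1-[4-(benzyloxy)-2,5-dihydroxyphenyl]ethan-1-one | CC(=O)c1cc(O)c(OCc2ccccc2)cc1O | intermediate
19 | 1-[4-(benzyloxy)-2-hydroxy-5-(methoxymethoxy)phenyl]ethan-1-one | CC(=O)c1cc(OCOC)c(OCc2ccccc2)cc1O | intermediate
20 | methyl 3-phenylpropanoate | COC(=O)CCc1ccccc1 | starting material
21 | 1-[4-(benzyloxy)-2-hydroxy-5-(methoxymethoxy)phenyl]-5-phenylpentane-1,3-dione (not isolated) | O=C(CC(=O)CCc1ccccc1)c1cc(OCOC)c(OCc2ccccc2)cc1O | intermediate
22 | 7-(benzyloxy)-6-hydroxy-2-(2-phenylethyl)-4H-chromen-4-one | O=c1cc(CCc2ccccc2)oc2cc(OCc3ccccc3)c(O)cc12 | intermediate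
23 | 3-[(1R)-1-{[7-(benzyloxy)-4-oxo-2-(2-phenylethyl)-4H-chromen-6-yl]oxy}prop-2-en-1-yl]-2-[(1S)-1-(tert-butyldimethylsilyloxy)prop-2-en-1-yl]-6-(2-phenylethyl)-4H-pyran-4-one | O=c1cc(CCc2ccccc2)oc([C@@H](O[Si](C)(C)C(C)(C)C)C=C)c1[C@H](Oc1cc2c(=O)cc(CCc3ccccc3)oc2cc1OCc1ccccc1)C=C | intermediate
24 | (5R,8S)-5-{[7-(benzyloxy)-4-oxo-2-(2-phenylethyl)-4H-chromen-6-yl]oxy}-8-(tert-butyldimethylsilyloxy)-2-(2-phenylethyl)-5,8-dihydro-4H-chromen-4-one (not isolated) | O=c1cc(CCc2ccccc2)oc2c1[C@H](Oc1cc3c(=O)cc(CCc4ccccc4)oc3cc1OCc1ccccc1)C=C[C@@H]2O[Si](C)(C)C(C)(C)C | intermediate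
25 | (5S,6S,7R,8S)-5-{[7-(benzyloxy)-4-oxo-2-(2-phenylethyl)-4H-chromen-6-yl]oxy}-8-(tert-butyldimethylsilyloxy)-6,7-dihydroxy-2-(2-phenylethyl)-5,6,7,8-tetrahydro-4H-chromen-4-one | O=c1cc(CCc2ccccc2)oc2c1[C@H](Oc1cc3c(=O)cc(CCc4ccccc4)oc3cc1OCc1ccccc1)[C@@H](O)[C@@H](O)[C@@H]2O[Si](C)(C)C(C)(C)C | intermediate
26 | (5S,6S,7R,8S)-5-{[7-(benzyloxy)-4-oxo-2-(2-phenylethyl)-4H-chromen-6-yl]oxy}-6,7,8-trihydroxy-2-(2-phenylethyl)-5,6,7,8-tetrahydro-4H-chromen-4-one | O=c1cc(CCc2ccccc2)oc2c1[C@H](Oc1cc3c(=O)cc(CCc4ccccc4)oc3cc1OCc1ccccc1)[C@@H](O)[C@@H](O)[C@@H]2O | intermediate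
27 | (5S,6S,7R,8S)-6,7,8-trihydroxy-5-{[7-hydroxy-4-oxo-2-(2-phenylethyl)-4H-chromen-6-yl]oxy}-2-(2-phenylethyl)-5,6,7,8-tetrahydro-4H-chromen-4-one | O=c1cc(CCc2ccccc2)oc2c1[C@H](Oc1cc3c(=O)cc(CCc4ccccc4)oc3cc1O)[C@@H](O)[C@@H](O)[C@@H]2O | target

**Step count**

Total: 17 steps. Longest linear sequence: 12 steps (steps 1, 2, 3, 4, 7, 8, 9, 10, 14, 15, 16, 17).

**Steps most likely to fail**

Step 15. Diene 24 may lose the phenol by 1,4-elimination and aromatise before osmium reaches it. Ruthenium hydrides may shift the allylic double bonds before ring closure. Ruthenium residues oxidised by NMO may over-oxidise the diol. Fallback, from 23 and back to 25: the C6–C7 bond is made by reductive carbonyl coupling, so no diene is formed. Both vinyl groups of 23 are cleaved (OsO4 cat., NaIO4, 2,6-lutidine, dioxane–H2O) to the dialdehyde F1. SmI2 (THF, tBuOH, −78 °C) then joins the two formyl carbons in an intramolecular pinacol coupling. This should give the cis-diol anti to the two neighbouring oxygen substituents, which is 25.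

Step 14. Ionisation and attack at an allyl terminus flanked by the pyranone carbonyl and the silyloxyallyl arm may be slow, so the linear ether could prevail or the diastereoselectivity could be poor. Fallback, from 15 and back to 23: Sharpless asymmetric epoxidation of 15 (Ti(OiPr)4, D-(−)-diisopropyl tartrate, tBuOOH, 4 Å sieves, CH2Cl2, −20 °C) should give the (2R,3R)-epoxy alcohol F2. Phenol 22 (Ti(OiPr)4-mediated, or as its sodium salt) opens F2 at the pyranone-bearing carbon with inversion to the aryloxy diol F3. The terminal diol of F3 is then turned into the vinyl group (PPh3, I2, imidazole, toluene, 80 °C), which gives 23.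

Step 8. Iodination may spill over to the methoxy-enone carbon, or the amine may exchange with the methoxy group and blur the regiochemistry. The configuration at the silyloxy carbon may also erode through enamine–iminium tautomerism during the acid ring closure. Fallback, from 6 and back to 13: iodine is introduced before the phenylethyl half is attached. The lithium acetylide of 6 is acylated with N-methoxy-N-methylacetamide to the methyl ynone F4. Pyrrolidine and then N-iodosuccinimide give the iodo-enaminone F5, which has a single nucleophilic carbon. Kinetic deprotonation of its methyl ketone (LiN(SiMe3)2, THF, −78 °C) and acylation with 3-phenylpropanoyl chloride give the β-diketone F6. CF3CO2H in CH2Cl2 closes the pyranone with loss of pyrrolidine, giving 13.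

**Further compounds**

F1 | step 15 | (2S)-2-{[7-(benzyloxy)-4-oxo-2-(2-phenylethyl)-4H-chromen-6-yl]oxy}-2-{2-[(1R)-1-(tert-butyldimethylsilyloxy)-2-oxoethyl]-4-oxo-6-(2-phenylethyl)-4H-pyran-3-yl}acetaldehyde | O=c1cc(CCc2ccccc2)oc([C@@H](O[Si](C)(C)C(C)(C)C)C=O)c1[C@H](Oc1cc2c(=O)cc(CCc3ccccc3)oc2cc1OCc1ccccc1)C=O
F2 | step 14 | 3-[(2R,3R)-3-(hydroxymethyl)oxiran-2-yl]-6-(2-phenylethyl)-2-[(1S)-1-(tert-butyldimethylsilyloxy)prop-2-en-1-yl]-4H-pyran-4-one | O=c1cc(CCc2ccccc2)oc([C@@H](O[Si](C)(C)C(C)(C)C)C=C)c1[C@H]3O[C@@H]3CO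
F3 | step 14 | 3-[(1S,2R)-1-{[7-(benzyloxy)-4-oxo-2-(2-phenylethyl)-4H-chromen-6-yl]oxy}-2,3-dihydroxypropyl]-6-(2-phenylethyl)-2-[(1S)-1-(tert-butyldimethylsilyloxy)prop-2-en-1-yl]-4H-pyran-4-one | O=c1cc(CCc2ccccc2)oc([C@@H](O[Si](C)(C)C(C)(C)C)C=C)c1[C@H](Oc1cc2c(=O)cc(CCc3ccccc3)oc2cc1OCc1ccccc1)[C@H](O)CO
F4 | step 8 | (5S)-5-(tert-butyldimethylsilyloxy)hept-6-en-3-yn-2-one | C=C[C@H](O[Si](C)(C)C(C)(C)C)C#CC(C)=O
F5 | step 8 | (3Z,5S)-5-(tert-butyldimethylsilyloxy)-3-iodo-4-(pyrrolidin-1-yl)hepta-3,6-dien-2-one | C=C[C@H](O[Si](C)(C)C(C)(C)C)/C(N1CCCC1)=C(/I)C(C)=O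
F6 | step 8 | (6Z,8S)-8-(tert-butyldimethylsilyloxy)-6-iodo-1-phenyl-7-(pyrrolidin-1-yl)deca-6,9-diene-3,5-dione | C=C[C@H](O[Si](C)(C)C(C)(C)C)/C(N1CCCC1)=C(/I)C(=O)CC(=O)CCc1ccccc1
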